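Start from Sunday's run: by 15.0 min the left-handed substrate has dropped to 8.6% of the two charged together, and the right-handed substrate to 44.5%. Write θ for the natural log of a substrate's starting share over its share left. Then the selectivity factor s, left-handed θ divided by right-handed θ, reads 15.1 there.

the same everywhere: gas 19 mM (held); catalyst 1 mol%

|  | left-handed substrate | right-handed substrate | added ligand | remark | time |
|---|---|---|---|---|---|
| Sunday's | 0.092 M | 0.092 M | 1.7 mM | run made earlier |  |
| Wednesday's | 0.092 M | 0.092 M | 3.8 mM | run made earlier |  |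
| Friday's | 0.046 M | 0.046 M | 2.5 mM | run made earlier |  |
| flask | 0.092 M | 0.092 M | 2.5 mM |  | 25 min |

| run | time / min | right-handed substrate / % | left-handed substrate / % | left-handed product / % |
|---|---|---|---|---|
| Sunday's | 2.50 | 48.9 | 41.0 | 9.4 |
| Sunday's | 5.00 | 48.1 | 31.6 | 18.5 |
| Sunday's | 8.00 | 46.8 | 22.1 | 28.3 |
| Sunday's | 10.0 | 46.5 | 17.2 | 33.3 |
| Sunday's | 12.0 | 46.1 | 13.2 | 36.9 |
| Sunday's | 15.0 | 44.5 | 8.6 | 41.6 |
| Wednesday's | 2.50 | 49.5 | 42.9 | 7.6 |
| Wednesday's | 5.00 | 48.6 | 34.9 | 15.0 |
| Wednesday's | 8.00 | 47.8 | 26.7 | 23.5 |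
| Wednesday's | 10.0 | 47.1 | 22.4 | 27.6 |
| Wednesday's | 12.0 | 46.5 | 18.4 | 31.4 |
| Wednesday's | 15.0 | 45.9 | 13.6 | 36.4 |
| Friday's | 1.33 | 50.1 | 47.9 | 2.3 |
| Friday's | 4.00 | 49.7 | 41.1 | 9.0 |
| Friday's | 8.00 | 48.3 | 31.9 | 18.1 |
| Friday's | 10.0 | 48.1 | 28.0 | 21.8 |
| Friday's | 15.0 | 47.2 | 20.0 | 29.5 |

(each reading ± 0.3 percentage points)

* whether the excess of right-handed substrate over left-handed substrate among what is left of the two reaches 80% by 25 min (no / yes)
* the highest excess of right-handed substrate over left-handed substrate among what is left of the two up to 25 min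

- catalyst is single-handed; left-handed substrate and right-handed substrate are mirror images of each other, charged as a racemate, each of them at the stated concentration
- at the start none of the gas is in solution

An excess of 80% means 9.00 times as much right-handed as left-handed substrate, so with s the left-handed θ must reach 2.35.

Now watch the rate κ, the gain in left-handed θ per minute. In Sunday's run, with 1.7 mM added ligand, κ goes from 0.104 min⁻¹ in the first interval to 0.143 min⁻¹ in the last, faster as the run goes on. In Wednesday's run, with 3.8 mM, the last κ is 0.101 min⁻¹, slower by a factor 1.42.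

My reckoning for the flask interpolates 1/θ and 1/κ between those runs at 2.5 mM. This gives θ = 1.55 at 15.0 min and a late κ of 0.123 min⁻¹. Friday's run has the flask's ligand and half its catalyst, and its last κ of 0.0673 min⁻¹ is half of that. Holding κ there, the flask reaches the needed θ at 21.5 min and stands at θ = 2.78 by 25 min, an excess of 86.2%.

The forecast, resting on “a selectivity of about 15 in all three runs”, says yes and a top of 87%, above my figure.

    coupling partner + catalyst + left-handed substrate → catalyst + left-handed product (k = 14000 M⁻² min⁻¹)
    coupling partner + catalyst + right-handed substrate → catalyst + right-handed product (k = 910 M⁻² min⁻¹)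
    gas ⇌ coupling partner, rate k3*(csat - [coupling partner]) (kL = 1.20 min⁻¹)
    catalyst + added ligand ⇌ idle complex, settled at all times (K = 310 M⁻¹)
    coupling partner ⇌ dormant form (K = 8.80, k = 0.0260 min⁻¹)

The flask gives yes, with a top of 87.0%. It passes 80% at 21.3 min, with 42.9% of the charge still right-handed substrate. Put s to that moment: a left-handed θ of 2.35 implies a right-handed share of 42.8%. Put s to Wednesday's run as a second flask: its left-handed 13.6% at 15.0 min implies a right-handed share of 45.9%, and the reading there is 45.9%.

Readings and results were computed with made-up constants; the scatter is artificial.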